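**Retrosynthetic overview**
- Target ⇐ bis(triethylsilyl) ether of the corresponding diol (both aldehydes unveiled in one Swern operation) ⇐ ring ketone at the acetoxy carbon (hydride, then acetylation in the same flask).
- Cyclononadienone ⇐ Claisen ring expansion of a 2-alkylidene-2,3,6,7-tetrahydrooxepine; this one [3,3] shift makes the C8–C9 bond, both ring methine stereocentres, the C6=C7 alkene and the nine-membered ring.
- Oxepine ⇐ ring-closing metathesis of an acyclic allyl vinyl ether ⇐ copper-catalysed O-alkenylation of a secondary allylic alcohol with an E-iodoalkene.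
- Iodoalkene ⇐ (R)-citronellal (supplies the side-chain stereocentre); allylic alcohol ⇐ 2-deoxy-D-ribose (its C3 carbinol becomes the transient centre whose chirality is relayed to C8 and C9).
- Ring order: seven-membered oxacycle first (metathesis), then the nine-membered carbocycle (sigmatropic ring expansion).

Assumption: the target is made exactly as the SMILES is written (R at C1, C8, C9 and C10; cis ring bonds at both ring alkenes); locants used for all intermediates: C1 (CH–OAc), C2, C3 (CH3), C4, C5, C6, C7 (carries C18), C8 (carries C19), C9 (carries side-chain methine C10).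

**Step 1**
Reactants: 1 (R)-citronellal [(3R)-3,7-dimethyloct-6-enal]
Product: 3 (3R)-3,7-dimethyloct-6-en-1-yne, via enol nonaflate 2 (not isolated)
Conditions: n-C4F9SO2F, P2-Et phosphazene base, DMF, −30 °C → rt
Reagents that add atoms: none
Why: Enol nonaflate formation followed by base-induced beta-elimination (a one-pot aldehyde-to-terminal-alkyne dehydration) removes only the carbonyl oxygen and the two alpha-hydrogens, so the methyl-bearing stereocentre (the future C10) is carried over unchanged from citronellal.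

**Step 2**
Reactants: 3 (3R)-3,7-dimethyloct-6-en-1-yne
Product: 4 (6R)-2,6,10-trimethylundeca-1,9-dien-4-yne
Conditions: methallyl bromide, CuI (10 mol %), K2CO3, n-Bu4NBr (10 mol %), DMF, rt
Reagents that add atoms: methallyl bromide (3-bromo-2-methylprop-1-ene), C=C(C)CBr
Why: Copper-acetylide allylation (copper-catalysed SN2 coupling of a terminal alkyne with an allylic bromide) under carbonate base gives the skipped enyne without isomerising it to an allene.

**Step 3**
Reactants: 4 (6R)-2,6,10-trimethylundeca-1,9-dien-4-yne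
Product: 6 (4E,6R)-4-iodo-2,6,10-trimethylundeca-1,4,9-triene, via alkenylzirconocene chloride 5 (not isolated)
Conditions: Cp2Zr(H)Cl (1.3 equiv), THF, 40 °C; then I2, 0 °C
Reagents that add atoms: iodine, [I][I]
Why: Hydrozirconation adds Zr–H syn across the alkyne with zirconium settling on the less hindered carbon next to the CH2 group, and iodinolysis of the C–Zr bond with retention then gives the E-iodoalkene whose iodine is trans to the stereogenic side chain.

**Step 4**
Reactants: 7 2-deoxy-D-ribose
Product: 8 (2R,3S)-hex-5-ene-1,2,3-triol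
Conditions: Ph3PCH3Br, KOt-Bu, THF, 0 °C → reflux
Reagents that add atoms: methyltriphenylphosphonium bromide, C[P+](c1ccccc1)(c1ccccc1)c1ccccc1.[Br-]
Why: Wittig methylenation of the open-chain aldehyde tautomer of the lactol turns C1 of the sugar into a vinyl group and leaves both carbinol stereocentres untouched.

**Step 5**
Reactants: 8 (2R,3S)-hex-5-ene-1,2,3-triol
Product: 9 (2R,4S,5R)-2-phenyl-4-(prop-2-en-1-yl)-1,3-dioxan-5-ol
Conditions: PhCH(OMe)2, camphorsulfonic acid (cat.), CH2Cl2, rt
Reagents that add atoms: benzaldehyde dimethyl acetal, COC(OC)c1ccccc1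
Why: Acid-catalysed transacetalisation under thermodynamic control selects the six-membered 1,3-dioxane spanning the primary and the allyl-bearing hydroxyl because phenyl, allyl and hydroxyl can all be equatorial, which also fixes the new acetal centre as 2R relative to the two sugar-derived centres.

**Step 6**
Reactants: 9 (2R,4S,5R)-2-phenyl-4-(prop-2-en-1-yl)-1,3-dioxan-5-ol
Product: 10 (2R,4S)-2-phenyl-4-(prop-2-en-1-yl)-1,3-dioxan-5-one
Conditions: Dess–Martin periodinane, CH2Cl2, 0 °C → rt
Reagents that add atoms: none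
Why: Dess–Martin oxidation of the remaining secondary alcohol proceeds without base, and the adjacent stereocentre (the future C6) is additionally protected against epimerisation because its 2,4-cis diequatorial arrangement is the stable one.

**Step 7**
Reactants: 10 (2R,4S)-2-phenyl-4-(prop-2-en-1-yl)-1,3-dioxan-5-one
Product: 11 ethyl (2E)-2-[(2R,4S)-2-phenyl-4-(prop-2-en-1-yl)-1,3-dioxan-5-ylidene]acetate
Conditions: Ph3P=CHCO2Et, toluene, 60 °C
Reagents that add atoms: ethyl (triphenylphosphoranylidene)acetate, CCOC(=O)C=P(c1ccccc1)(c1ccccc1)c1ccccc1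
Why: Wittig olefination with a stabilised ylide gives the exocyclic enoate with the ester on the side of the unsubstituted ring CH2, away from the equatorial allyl group (allylic 1,3-strain), which defines the later cis relationship of C18 and C19.

**Step 8**
Reactants: 11 ethyl (2E)-2-[(2R,4S)-2-phenyl-4-(prop-2-en-1-yl)-1,3-dioxan-5-ylidene]acetate
Product: 12 (2E)-2-[(2R,4S)-2-phenyl-4-(prop-2-en-1-yl)-1,3-dioxan-5-ylidene]ethan-1-ol
Conditions: i-Bu2AlH (2.2 equiv), CH2Cl2, −78 °C
Reagents that add atoms: none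
Why: DIBAL-H 1,2-reduction of the conjugated ester at −78 °C stops cleanly at the allylic alcohol and touches neither the benzylidene acetal nor the alkene geometry.

**Step 9**
Reactants: 12 (2E)-2-[(2R,4S)-2-phenyl-4-(prop-2-en-1-yl)-1,3-dioxan-5-ylidene]ethan-1-ol
Product: 13 (2E,4S)-3-(hydroxymethyl)hepta-2,6-diene-1,4-diol
Conditions: pyridinium p-toluenesulfonate (cat.), MeOH, rt
Reagents that add atoms: none
Why: Acid-catalysed transacetalisation to methanol (benzylidene acetal cleavage) releases the 1,3-diol under conditions too mild to ionise the allylic alcohols or to affect the carbinol stereocentre.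

**Step 10**
Reactants: 13 (2E,4S)-3-(hydroxymethyl)hepta-2,6-diene-1,4-diol
Product: 14 (2E,4S)-1-[(triethylsilyl)oxy]-3-{[(triethylsilyl)oxy]methyl}hepta-2,6-dien-4-ol
Conditions: Et3SiCl (2.05 equiv), imidazole, CH2Cl2, −40 °C
Reagents that add atoms: chlorotriethylsilane, CC[Si](Cl)(CC)CC
Why: Chemoselective silylation works because the two primary hydroxyls react far faster with the silyl chloride at low temperature than the secondary hydroxyl, which is flanked by a fully substituted alkene carbon.

**Step 11**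
Reactants: 14 (2E,4S)-1-[(triethylsilyl)oxy]-3-{[(triethylsilyl)oxy]methyl}hepta-2,6-dien-4-ol; 6 (4E,6R)-4-iodo-2,6,10-trimethylundeca-1,4,9-triene
Product: 15 (2E,4S)-4-{[(4E,6R)-2,6,10-trimethylundeca-1,4,9-trien-4-yl]oxy}-1-[(triethylsilyl)oxy]-3-{[(triethylsilyl)oxy]methyl}hepta-2,6-diene
Conditions: CuI (10 mol %), 3,4,7,8-tetramethyl-1,10-phenanthroline (20 mol %), Cs2CO3, toluene, 80 °C
Reagents that add atoms: none
Why: Copper-catalysed Ullmann-type C–O cross-coupling of an iodoalkene with an alcohol occurs with retention at the alkene and without touching the carbinol C–O bond, so it delivers the E-enol ether (side chain trans to oxygen) with the S carbinol centre intact.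

**Step 12**
Reactants: 15 (2E,4S)-4-{[(4E,6R)-2,6,10-trimethylundeca-1,4,9-trien-4-yl]oxy}-1-[(triethylsilyl)oxy]-3-{[(triethylsilyl)oxy]methyl}hepta-2,6-diene
Product: 17 (3Z,6E,8R,9R)-3-methyl-9-[(2R)-6-methylhept-5-en-2-yl]-7,8-bis{[(triethylsilyl)oxy]methyl}cyclonona-3,6-dien-1-one, via alkylidene tetrahydrooxepine 16 (not isolated)
Conditions: second-generation Grubbs catalyst RuCl2(=CHPh)(H2IMes)(PCy3) (5 mol %), toluene (5 mM), 60 °C; then DMSO (50 equiv per Ru), K2CO3, 165 °C, sealed tube
Reagents that add atoms: none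
Why: Ring-closing metathesis between the allyl and methallyl groups gives the seven-membered 2-alkylidene oxacycle whose new trisubstituted alkene is necessarily ring-cis, and the following Claisen rearrangement ([3,3]-sigmatropic ring expansion) is forced by the ring tether through a chair transition state with C5 pseudo-axial and the side chain and C19 pseudo-equatorial, so the S configuration of the breaking C6–O carbon is relayed into 8R and 9R while the new C6=C7 alkene is formed ring-cis.

**Step 13**
Reactants: 17 (3Z,6E,8R,9R)-3-methyl-9-[(2R)-6-methylhept-5-en-2-yl]-7,8-bis{[(triethylsilyl)oxy]methyl}cyclonona-3,6-dien-1-one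
Product: 19 (1R,3Z,6E,8R,9R)-3-methyl-9-[(2R)-6-methylhept-5-en-2-yl]-7,8-bis{[(triethylsilyl)oxy]methyl}cyclonona-3,6-dien-1-yl acetate, via aluminium alkoxide 18 (not isolated)
Conditions: i-Bu2AlH, CH2Cl2, −78 °C; then pyridine, DMAP, Ac2O, −78 → 0 °C
Reagents that add atoms: acetic anhydride, CC(=O)OC(C)=O
Why: Reductive acetylation (DIBAL-H reduction, then acylation of the aluminium alkoxide in the same flask) should set C1 as R because hydride reaches the carbonyl from the convex face of the folded cis,cis-cyclononadienone, anti to the C8–C9 ring bond and to the C6=C7 alkene lying across the ring, which places the new oxygen trans to the side chain.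

**Step 14**
Reactants: 19 (1R,3Z,6E,8R,9R)-3-methyl-9-[(2R)-6-methylhept-5-en-2-yl]-7,8-bis{[(triethylsilyl)oxy]methyl}cyclonona-3,6-dien-1-yl acetate
Product: 20 (1R,3Z,6E,8R,9R)-7,8-diformyl-3-methyl-9-[(2R)-6-methylhept-5-en-2-yl]cyclonona-3,6-dien-1-yl acetate
Conditions: (COCl)2, DMSO, CH2Cl2, −78 → −40 °C; then Et3N, −78 → 0 °C
Reagents that add atoms: none
Why: Swern oxidation applied directly to primary triethylsilyl ethers (the chlorosulfonium salt cleaves the O–Si bonds and the alkoxysulfonium ions collapse to aldehydes) unveils both formyl groups in one operation at low temperature, which avoids the lactol trap of stepwise 1,4-diol oxidation and keeps the base-sensitive C8 centre and the alkene positions intact.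

**Compound list**

1 | (R)-citronellal, (3R)-3,7-dimethyloct-6-enal | O=CC[C@H](C)CCC=C(C)C | starting material
2 | (3R)-3,7-dimethylocta-1,6-dien-1-yl nonafluorobutane-1-sulfonate (E/Z mixture at the enol alkene) | FC(F)(F)C(F)(F)C(F)(F)C(F)(F)S(=O)(=O)OC=C[C@H](C)CCC=C(C)C | intermediate
3 | (3R)-3,7-dimethyloct-6-en-1-yne | C#C[C@H](C)CCC=C(C)C | intermediate
4 | (6R)-2,6,10-trimethylundeca-1,9-dien-4-yne | C=C(C)CC#C[C@H](C)CCC=C(C)C | intermediate
5 | chloro[(4E,6R)-2,6,10-trimethylundeca-1,4,9-trien-4-yl]zirconocene (cyclopentadienyl rings drawn sigma-bonded) | C=C(C)C/C(=C\[C@H](C)CCC=C(C)C)[Zr](Cl)(C1C=CC=C1)C1C=CC=C1 | intermediate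
6 | (4E,6R)-4-iodo-2,6,10-trimethylundeca-1,4,9-triene | C=C(C)C/C(I)=C\[C@H](C)CCC=C(C)C | intermediate
7 | 2-deoxy-D-ribose (drawn as the open-chain aldehyde) | O=CC[C@H](O)[C@H](O)CO | starting material
8 | (2R,3S)-hex-5-ene-1,2,3-triol | C=CC[C@H](O)[C@H](O)CO | intermediate
9 | (2R,4S,5R)-2-phenyl-4-(prop-2-en-1-yl)-1,3-dioxan-5-ol | C=CC[C@@H]1O[C@H](c2ccccc2)OC[C@H]1O | intermediate
10 | (2R,4S)-2-phenyl-4-(prop-2-en-1-yl)-1,3-dioxan-5-one | C=CC[C@@H]1O[C@H](c2ccccc2)OCC1=O | intermediate
11 | ethyl (2E)-2-[(2R,4S)-2-phenyl-4-(prop-2-en-1-yl)-1,3-dioxan-5-ylidene]acetate | C=CC[C@@H]1O[C@H](c2ccccc2)OC/C1=C\C(=O)OCC | intermediate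
12 | (2E)-2-[(2R,4S)-2-phenyl-4-(prop-2-en-1-yl)-1,3-dioxan-5-ylidene]ethan-1-ol | C=CC[C@@H]1O[C@H](c2ccccc2)OC/C1=C\CO | intermediate
13 | (2E,4S)-3-(hydroxymethyl)hepta-2,6-diene-1,4-diol | C=CC[C@H](O)/C(CO)=C/CO | intermediate
14 | (2E,4S)-1-[(triethylsilyl)oxy]-3-{[(triethylsilyl)oxy]methyl}hepta-2,6-dien-4-ol | C=CC[C@H](O)/C(CO[Si](CC)(CC)CC)=C/CO[Si](CC)(CC)CC | intermediate
15 | (2E,4S)-4-{[(4E,6R)-2,6,10-trimethylundeca-1,4,9-trien-4-yl]oxy}-1-[(triethylsilyl)oxy]-3-{[(triethylsilyl)oxy]methyl}hepta-2,6-diene | C=C(C)C/C(O[C@@H](CC=C)/C(CO[Si](CC)(CC)CC)=C/CO[Si](CC)(CC)CC)=C\[C@H](C)CCC=C(C)C | intermediate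
16 | (2E,7S)-7-{(2E)-1,4-bis[(triethylsilyl)oxy]but-2-en-2-yl}-2-[(2R)-2,6-dimethylhept-5-en-1-ylidene]-4-methyl-2,3,6,7-tetrahydrooxepine | O1[C@H](/C(CO[Si](CC)(CC)CC)=C/CO[Si](CC)(CC)CC)C/C=C(C)\C/C1=C\[C@H](C)CCC=C(C)C | intermediate
17 | (3Z,6E,8R,9R)-3-methyl-9-[(2R)-6-methylhept-5-en-2-yl]-7,8-bis{[(triethylsilyl)oxy]methyl}cyclonona-3,6-dien-1-one | O=C1C/C(C)=C\C/C=C(/CO[Si](CC)(CC)CC)[C@H](CO[Si](CC)(CC)CC)[C@H]1[C@H](C)CCC=C(C)C | intermediate
18 | diisobutylaluminium (1R,3Z,6E,8R,9R)-3-methyl-9-[(2R)-6-methylhept-5-en-2-yl]-7,8-bis{[(triethylsilyl)oxy]methyl}cyclonona-3,6-dien-1-olate | CC(C)C[Al](CC(C)C)O[C@@H]1C/C(C)=C\C/C=C(/CO[Si](CC)(CC)CC)[C@H](CO[Si](CC)(CC)CC)[C@H]1[C@H](C)CCC=C(C)C | intermediate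
19 | (1R,3Z,6E,8R,9R)-3-methyl-9-[(2R)-6-methylhept-5-en-2-yl]-7,8-bis{[(triethylsilyl)oxy]methyl}cyclonona-3,6-dien-1-yl acetate | CC(=O)O[C@@H]1C/C(C)=C\C/C=C(/CO[Si](CC)(CC)CC)[C@H](CO[Si](CC)(CC)CC)[C@H]1[C@H](C)CCC=C(C)C | intermediate
20 | (1R,3Z,6E,8R,9R)-7,8-diformyl-3-methyl-9-[(2R)-6-methylhept-5-en-2-yl]cyclonona-3,6-dien-1-yl acetate (CNP0113811.6) | CC(=O)O[C@@H]1C/C(C)=C\C/C=C(/C=O)[C@H](C=O)[C@H]1[C@H](C)CCC=C(C)C | target

**Totals**
Total step count: 14 (steps 1–3 give iodoalkene 6, steps 4–10 give alcohol 14, steps 11–14 join and finish).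
Longest linear sequence: 11 steps (7 → 20 through steps 4–14).

**Steps most likely to fail, with fallbacks**

Step 11 is the most exposed: a hindered secondary allylic alcohol has to be joined to an iodoalkene that is fully substituted at the reacting carbon, so the coupling may be slow and the iodide may be lost by elimination. The fallback sets out from enyne 4: hydroboration with pinacolborane catalysed by Cp2Zr(H)Cl puts boron on the same carbon and with the same geometry as the iodine of 6 and gives the pinacol alkenylboronate F1. An oxidative copper-mediated alkenyl–oxygen coupling of F1 with alcohol 14 (Cu(OAc)2, Et3N, 4 Å molecular sieves, air, CH2Cl2, rt; Chan–Lam-type, retention at the alkene) then gives allyl vinyl ether 15, where the route is rejoined.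

Step 13 rests on a conformational argument for a nine-membered ring, and the hydride may enter from the other face. The fallback sets out from ketone 17: reduction under Luche conditions (NaBH4, CeCl3·7H2O, MeOH, −40 °C) and isolation gives, in that case, the C1-epimeric alcohol F2. Mitsunobu esterification with acetic acid (PPh3, diisopropyl azodicarboxylate, toluene, 0 °C) inverts C1 and returns to acetate 19.

Step 14 asks one operation to cleave two silyl ethers and oxidise both carbons next to an epimerisable centre, and it may stall at a mono-aldehyde or erode C8. The fallback sets out from acetate 19: HF·pyridine buffered with pyridine in THF at 0 °C removes both silyl groups to give the diol acetate F3. A conventional Swern oxidation of the free 1,4-diol (both hydroxyls activated before base is added, i-Pr2NEt at −78 °C) then gives target 20.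

**Further compounds**
F1 | step 11 | 4,4,5,5-tetramethyl-2-[(4Z,6R)-2,6,10-trimethylundeca-1,4,9-trien-4-yl]-1,3,2-dioxaborolane | C=C(C)C/C(B1OC(C)(C)C(C)(C)O1)=C\[C@H](C)CCC=C(C)C
F2 | step 13 | (1S,3Z,6E,8R,9R)-3-methyl-9-[(2R)-6-methylhept-5-en-2-yl]-7,8-bis{[(triethylsilyl)oxy]methyl}cyclonona-3,6-dien-1-ol | O[C@H]1C/C(C)=C\C/C=C(/CO[Si](CC)(CC)CC)[C@H](CO[Si](CC)(CC)CC)[C@H]1[C@H](C)CCC=C(C)C
F3 | step 14 | (1R,3Z,6E,8R,9R)-7,8-bis(hydroxymethyl)-3-methyl-9-[(2R)-6-methylhept-5-en-2-yl]cyclonona-3,6-dien-1-yl acetate | CC(=O)O[C@@H]1C/C(C)=C\C/C=C(/CO)[C@H](CO)[C@H]1[C@H](C)CCC=C(C)C
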